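**Plan**

1. Numbering (icetexane = 9(10→20)-abeo-abietane): ring A = C1–C5 and C10 (gem-dimethyl on C4); C20 = the CH2 between C10 and C9; C7 = hemiketal carbon; ring C = C8, C9, C11–C14.
2. Enabling feature: C7 is at the carboxyl oxidation level and lies 1,3 across the bridging oxygen from quaternary C10, which also carries C20. The oxolane ring (O, C10, C5, C6, C7) can therefore exist first as a γ-lactone whose carbonyl C7 is the sixth atom round from ring-C carbon C8.
3. Retrosynthetic cuts, in order: quinone → methoxyarene; C5–H → C5=C6; C7–C8 (aryllithium onto butenolide carbonyl); butenolide C5=C6 and O–C7 (ketol plus a C2 ylide); benzylic C20–O of an epoxide; epoxide → enone; C10=C20 (aldol).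
4. Forward: rings A and C are bought; the oxolane ring is made as a butenolide (step 4); the pyran ring, and with it the seven-membered carbocycle, closes last through the C8–C7 bond (step 6); then C5=C6 is saturated and ring C is oxidised.
5. Stereochemistry: C10 from the catalyst-controlled epoxidation (step 2); C7 from C10 through the bridge (step 6); C5 last, by hydrogenation from the oxygen-bridge face of the bicyclic alkene (step 7).
6. The C5=C6 bond is a helper: it leaves C10 as the only stereocentre before the key step and is removed only inside the bicycle, where it should give the junction with H5 syn to the bridging oxygen. Saturating the butenolide earlier would be expected to give the cis-fused lactone, which has the wrong C5.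

Key step: step 6

Assumption: from compound 12 onwards the bridged hemiketal is taken to be the resting ring–chain tautomer of the 10-hydroxy-7-ketone, as the target is drawn; compound 2 is taken to be a catalogue compound.

**Step 1**
Reactants: 1 2,2-dimethylcyclohexan-1-one; 2 3,5-dimethoxy-4-(propan-2-yl)benzaldehyde
Product: 4 (6E)-6-[(3,5-dimethoxy-4-isopropylphenyl)methylidene]-2,2-dimethylcyclohexan-1-one, via aldol adduct 3 (not isolated)
Conditions: KOH, EtOH, reflux
Reagents that add atoms: none
Why: Claisen–Schmidt crossed aldol condensation: 1 can enolise only at C6 and 2 cannot enolise, and E1cB loss of water from aldol 3 should give the conjugated enone as the E isomer (aryl anti to the carbonyl), the thermodynamic geometry.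

**Step 2**
Reactants: 4 (6E)-6-[(3,5-dimethoxy-4-isopropylphenyl)methylidene]-2,2-dimethylcyclohexan-1-one
Product: 5 (2R,3S)-2-(3,5-dimethoxy-4-isopropylphenyl)-5,5-dimethyl-1-oxaspiro[2.5]octan-4-one
Conditions: 30% aq. H2O2, LiOH·H2O, O-benzyl-N-(9-anthracenylmethyl)cinchonidinium bromide (10 mol %), n-Bu2O, 0 °C
Reagents that add atoms: hydrogen peroxide, OO
Why: Weitz–Scheffer nucleophilic epoxidation under chiral phase-transfer catalysis: the ammonium hydroperoxide ion pair adds to the β-carbon of the s-cis-locked E-enone and the enolate closes onto oxygen with retention of the E geometry, the catalyst choosing the enone face so that the spiro carbon (the later C10) is S; the quasi-enantiomeric cinchoninium salt attacks the other face.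

**Step 3**
Reactants: 5 (2R,3S)-2-(3,5-dimethoxy-4-isopropylphenyl)-5,5-dimethyl-1-oxaspiro[2.5]octan-4-one
Product: 6 (2S)-2-[(3,5-dimethoxy-4-isopropylphenyl)methyl]-2-hydroxy-6,6-dimethylcyclohexan-1-one
Conditions: H2 (1 atm), 5% Pd/BaSO4, EtOAc, rt
Reagents that add atoms: none
Why: Hydrogenolysis of the benzylic C–O bond of an aryl epoxide (the reaction type that turns chalcone epoxides into α-hydroxy dihydrochalcones) leaves the non-benzylic tertiary C–O bond alone, so the tertiary ketol should form with the spiro stereocentre unchanged.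

**Step 4**
Reactants: 6 (2S)-2-[(3,5-dimethoxy-4-isopropylphenyl)methyl]-2-hydroxy-6,6-dimethylcyclohexan-1-one
Product: 8 (7aS)-7a-[(3,5-dimethoxy-4-isopropylphenyl)methyl]-4,4-dimethyl-5,6,7,7a-tetrahydro-1-benzofuran-2(4H)-one, via acyl ylide 7 (not isolated)
Conditions: Ph3P=C=C=O (1.3 equiv), toluene, 110 °C
Reagents that add atoms: (triphenylphosphoranylidene)ketene, O=C=C=P(c1ccccc1)(c1ccccc1)c1ccccc1
Why: Butenolide synthesis with the cumulated ylide: the tertiary hydroxyl adds across the ketene C=C to give ester-stabilised ylide 7, which closes the five-membered ring by intramolecular Wittig olefination of the neighbouring ketone; C10 is not involved and keeps its configuration.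

**Step 5**
Reactants: 8 (7aS)-7a-[(3,5-dimethoxy-4-isopropylphenyl)methyl]-4,4-dimethyl-5,6,7,7a-tetrahydro-1-benzofuran-2(4H)-one
Product: 9 (7aS)-7a-[(2-iodo-3,5-dimethoxy-4-isopropylphenyl)methyl]-4,4-dimethyl-5,6,7,7a-tetrahydro-1-benzofuran-2(4H)-one
Conditions: N-iodosuccinimide (1.05 equiv), CF3CO2H (10 mol %), MeCN, 0 °C to rt
Reagents that add atoms: N-iodosuccinimide, O=C1CCC(=O)N1I
Why: Electrophilic aromatic iodination: the two free positions of ring C are equivalent (local mirror plane through C9 and C13) and each is ortho to one methoxy group and para to the other, so a single mono-iodide should form, while the electron-poor butenolide alkene does not react.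

**Step 6**
Reactants: 9 (7aS)-7a-[(2-iodo-3,5-dimethoxy-4-isopropylphenyl)methyl]-4,4-dimethyl-5,6,7,7a-tetrahydro-1-benzofuran-2(4H)-one
Product: 12 (7S,10S)-7,10-epoxy-12,14-dimethoxyicetexa-5,8,11,13-tetraen-7-ol, via aryllithium 10 (not isolated), via lithium hemiketalate 11 (not isolated)
Conditions: t-BuLi (2.1 equiv), THF, −100 °C to −78 °C; then aq. NH4Cl
Reagents that add atoms: none
Why: Iodine–lithium exchange, which at −100 °C should outrun attack of t-BuLi on the lactone, gives aryllithium 10, whose carbanionic C8 adds to the butenolide carbonyl C7 to give the bridged lithium hemiketalate 11, protonated on work-up to 12. The closest known reaction type is the Parham cyclization, here with a lactone as the internal electrophile, as in additions of aryllithiums to lactones that give lactols. The C8–C7 bond closes the pyran ring (C8, C9, C20, C10, O, C7) by 6-exo-trig attack on the C=O and, by the same bond, the seven-membered carbocycle (7-exo-trig), so the whole tetracyclic skeleton is complete after this step. The new stereocentre C7 is controlled by C10: the three-atom bridge C20–C9–C8 can reach the carbonyl only from the lactone face that carries C20, so (S)-C10 gives (S)-C7. The step needs 1,2- and not 1,4-addition and one addition only: the β-carbon C5 is fully substituted and flanked by two quaternary carbons, the aryllithium is a hard nucleophile, and adduct 11 is a tetrahedral alkoxide with no second aryl group within reach.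

**Step 7**
Reactants: 12 (7S,10S)-7,10-epoxy-12,14-dimethoxyicetexa-5,8,11,13-tetraen-7-ol
Product: 13 (5R,7S,10S)-7,10-epoxy-12,14-dimethoxyicetexa-8,11,13-trien-7-ol
Conditions: H2 (1 atm), [Ir(cod)(PCy3)(py)]PF6 (10 mol %), CH2Cl2, rt
Reagents that add atoms: none
Why: Homogeneous hydrogenation of the trisubstituted C5=C6 bond with the cationic iridium catalyst should occur from the exo face (the side of the bridging oxygen, which together with the C7 hydroxyl can bind iridium) because the endo face is covered by the C20–C9–C8 bridge and ring C; H5 then ends up syn to the bridging oxygen, which is the required (5R) centre and the less stable, trans-fused oxolane–ring A junction, set here under kinetic control.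

**Step 8**
Reactants: 13 (5R,7S,10S)-7,10-epoxy-12,14-dimethoxyicetexa-8,11,13-trien-7-ol
Product: 15 (5R,7S,10S)-7,10-epoxy-7-hydroxy-12-methoxyicetexa-8,12-diene-11,14-dione (the target), via phenol 14 (not isolated)
Conditions: (NH4)2Ce(NO3)6 (4.2 equiv), MeCN–H2O, 0 °C
Reagents that add atoms: water, O
Why: Oxidation of a methoxyarene to a methoxy-p-quinone (the reaction type that converts 3,4,5-trimethoxytoluene-type arenes into methoxy-p-quinones): the arene radical cation should be captured by water at C11, the only free ring position and para to the C14 methoxy group, to give p-methoxyphenol 14, which is oxidised further with loss of methanol from C14 while the C12 methoxy group survives as a vinylogous ester; C20 sits meta to both methoxy groups, which disfavours side-chain oxidation.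

**Compound list**

1 | 2,2-dimethylcyclohexan-1-one | CC1(C)CCCCC1=O | starting material
2 | 3,5-dimethoxy-4-(propan-2-yl)benzaldehyde | COc1cc(C=O)cc(OC)c1C(C)C | starting material
3 | 6-[(3,5-dimethoxy-4-isopropylphenyl)(hydroxy)methyl]-2,2-dimethylcyclohexan-1-one (aldol adduct, mixture of diastereomers, formed in the flask) | CC1(C)CCCC(C(O)c2cc(OC)c(C(C)C)c(OC)c2)C1=O | intermediate
4 | (6E)-6-[(3,5-dimethoxy-4-isopropylphenyl)methylidene]-2,2-dimethylcyclohexan-1-one | CC1(C)CCC/C(=C\c2cc(OC)c(C(C)C)c(OC)c2)C1=O | intermediate
5 | (2R,3S)-2-(3,5-dimethoxy-4-isopropylphenyl)-5,5-dimethyl-1-oxaspiro[2.5]octan-4-one | O=C1C(C)(C)CCC[C@@]12O[C@@H]2c1cc(OC)c(C(C)C)c(OC)c1 | intermediate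
6 | (2S)-2-[(3,5-dimethoxy-4-isopropylphenyl)methyl]-2-hydroxy-6,6-dimethylcyclohexan-1-one | O=C1C(C)(C)CCC[C@]1(O)Cc1cc(OC)c(C(C)C)c(OC)c1 | intermediate
7 | (1S)-1-[(3,5-dimethoxy-4-isopropylphenyl)methyl]-3,3-dimethyl-2-oxocyclohexyl (triphenyl-λ5-phosphanylidene)acetate (acyl ylide, formed in the flask) | O=C1C(C)(C)CCC[C@]1(OC(=O)C=P(c1ccccc1)(c1ccccc1)c1ccccc1)Cc1cc(OC)c(C(C)C)c(OC)c1 | intermediate
8 | (7aS)-7a-[(3,5-dimethoxy-4-isopropylphenyl)methyl]-4,4-dimethyl-5,6,7,7a-tetrahydro-1-benzofuran-2(4H)-one | O=C1O[C@]2(Cc3cc(OC)c(C(C)C)c(OC)c3)CCCC(C)(C)C2=C1 | intermediate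
9 | (7aS)-7a-[(2-iodo-3,5-dimethoxy-4-isopropylphenyl)methyl]-4,4-dimethyl-5,6,7,7a-tetrahydro-1-benzofuran-2(4H)-one | O=C1O[C@]2(Cc3cc(OC)c(C(C)C)c(OC)c3I)CCCC(C)(C)C2=C1 | intermediate
10 | aryllithium from 9 (lithium in place of iodine at C8, formed in the flask) | O=C1O[C@]2(Cc3cc(OC)c(C(C)C)c(OC)c3[Li])CCCC(C)(C)C2=C1 | intermediate
11 | lithium salt of hemiketal 12 (O–Li at C7, formed in the flask) | COc1cc2C[C@@]34CCCC(C)(C)C3=C[C@](O[Li])(O4)c2c(OC)c1C(C)C | intermediate
12 | (7S,10S)-7,10-epoxy-12,14-dimethoxyicetexa-5,8,11,13-tetraen-7-ol | COc1cc2C[C@@]34CCCC(C)(C)C3=C[C@](O)(O4)c2c(OC)c1C(C)C | intermediate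
13 | (5R,7S,10S)-7,10-epoxy-12,14-dimethoxyicetexa-8,11,13-trien-7-ol | COc1cc2C[C@@]34CCCC(C)(C)[C@H]3C[C@](O)(O4)c2c(OC)c1C(C)C | intermediate
14 | (5R,7S,10S)-7,10-epoxy-12,14-dimethoxyicetexa-8,11,13-triene-7,11-diol (phenol, formed in the flask) | COc1c(O)c2C[C@@]34CCCC(C)(C)[C@H]3C[C@](O)(O4)c2c(OC)c1C(C)C | intermediate
15 | (5R,7S,10S)-7,10-epoxy-7-hydroxy-12-methoxyicetexa-8,12-diene-11,14-dione | COC1=C(C(C)C)C(=O)C2=C(C[C@@]34CCCC(C)(C)[C@H]3C[C@]2(O)O4)C1=O | target

**Count**

Total steps: 8. Longest linear sequence: 8 steps (from 1 and 2 to 15).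

**Three steps most likely to fail**

Step 2. Enantioface discrimination may be poor, or of the wrong sense, for an aliphatic cyclic enone with a quaternary α′-carbon, so that the only catalyst-set stereocentre is not secured. Fallback, setting out from 4: hydrogenation (H2, 1 atm, Pd/C, EtOAc) saturates the enone to racemic 6-[(3,5-dimethoxy-4-isopropylphenyl)methyl]-2,2-dimethylcyclohexan-1-one F1. Its only possible enolate (KN(SiMe3)2, THF, −78 °C) is then oxidised with the enantiomer of (8,8-dichlorocamphorylsulfonyl)oxaziridine that delivers oxygen to the face giving the (S)-ketol. The stereocentre is thus set by reagent control in an enolate hydroxylation, not by an epoxidation, and the route is rejoined at 6.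

Step 4. The intramolecular Wittig olefination may stall at ylide 7, because the ketone is flanked by two quaternary carbons, and long heating could let the ketol rearrange. Fallback, setting out from 6: lithium ethoxyacetylide (3 equiv, THF, −78 to 0 °C), a slim nucleophile, adds to the ketone to give (2S)-1-(ethoxyethynyl)-2-[(3,5-dimethoxy-4-isopropylphenyl)methyl]-6,6-dimethylcyclohexane-1,2-diol F2 (either configuration at C1). Dilute H2SO4 in THF protonates the ynol ether, the neighbouring tertiary hydroxyl traps the resulting cation, and hydrolysis with loss of ethanol gives (7aS)-3a-hydroxy-7a-[(3,5-dimethoxy-4-isopropylphenyl)methyl]-4,4-dimethylhexahydro-1-benzofuran-2(3H)-one F3. SOCl2/pyridine dehydrates F3 towards the only available β-hydrogens (the lactone α-CH2), and the route is rejoined at 8.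

Step 8. The oxidant may attack other sites (benzylic C20, the hemiketal), or its acidity may open the strained bridge before ring C is oxidised. Fallback, setting out from 13: N-bromosuccinimide (MeCN, 0 °C) brominates the only free ring position to give (5R,7S,10S)-11-bromo-7,10-epoxy-12,14-dimethoxyicetexa-8,11,13-trien-7-ol F4. Miyaura borylation (B2pin2, Pd(dppf)Cl2, KOAc, dioxane, 90 °C) gives the 11-(4,4,5,5-tetramethyl-1,3,2-dioxaborolan-2-yl) compound F5, and NaBO3·4H2O in THF–H2O oxidises the C–B bond to the phenol. The route is thereby rejoined at 14, now isolated, and PhI(OAc)2 in MeCN–H2O should take it to 15 under mild, nearly neutral conditions.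

**Further compounds**

F1 | step 2 | 6-[(3,5-dimethoxy-4-isopropylphenyl)methyl]-2,2-dimethylcyclohexan-1-one (racemic) | CC1(C)CCCC(Cc2cc(OC)c(C(C)C)c(OC)c2)C1=O
F2 | step 4 | (2S)-1-(ethoxyethynyl)-2-[(3,5-dimethoxy-4-isopropylphenyl)methyl]-6,6-dimethylcyclohexane-1,2-diol (mixture at C1) | CCOC#CC1(O)C(C)(C)CCC[C@]1(O)Cc1cc(OC)c(C(C)C)c(OC)c1
F3 | step 4 | (7aS)-3a-hydroxy-7a-[(3,5-dimethoxy-4-isopropylphenyl)methyl]-4,4-dimethylhexahydro-1-benzofuran-2(3H)-one (mixture at C3a) | O=C1CC2(O)C(C)(C)CCC[C@@]2(Cc3cc(OC)c(C(C)C)c(OC)c3)O1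
F4 | step 8 | (5R,7S,10S)-11-bromo-7,10-epoxy-12,14-dimethoxyicetexa-8,11,13-trien-7-ol | COc1c(Br)c2C[C@@]34CCCC(C)(C)[C@H]3C[C@](O)(O4)c2c(OC)c1C(C)C
F5 | step 8 | (5R,7S,10S)-7,10-epoxy-12,14-dimethoxy-11-(4,4,5,5-tetramethyl-1,3,2-dioxaborolan-2-yl)icetexa-8,11,13-trien-7-ol | COc1c(B5OC(C)(C)C(C)(C)O5)c2C[C@@]34CCCC(C)(C)[C@H]3C[C@](O)(O4)c2c(OC)c1C(C)C
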